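## Retrosynthetic overview
1. The target comes from an acyclic epoxy-enal in the last step. CrCl2/LiI reduces a 2-(oxiranyl)acrylate to an O8-chelated allylchromium, C7 adds to the C6 enal (ten-membered carbocycle), and O6 closes on the ester (γ-lactone). C6, C7 and the free 8-OH all appear together.
2. C7 is a one-carbon linchpin bonded to two aldehyde carbons in turn. C7–C8 is made first, by sulfonium-ylide epoxidation of a C8 aldehyde with methyl 2-(bromomethyl)acrylate, and C8 is set by Felkin control from C9.
3. The α-acetoxy aldehyde comes from periodate excision of a glyceraldehyde-derived glycol. C9–C10 comes from a Nozaki–Hiyama–Kishi coupling of a (Z)-2-iodoallylic alcohol with (S)-glyceraldehyde acetonide, which sets C9.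
4. The (Z)-iodoalkene, which fixes the C1=C10 geometry, comes from an iodo-Wittig reaction on the C1 aldehyde cut out of nerol. Nerol supplies C1–C6, C15 and the Z C4=C5 alkene.
5. Ring order: carbocycle first, then lactone, both in the final flask.

Assumption: labels C1–C15 are germacrane numbers of the target (C6 lactone carbinol CH, C7 ring-fusion CH, C8 CHOH, C9 CHOAc, C10/C14 alkene carbon and its CH2O-acyl group, C4/C15 alkene carbon and its methyl, C11/C12/C13 lactone α-carbon, carbonyl and exocyclic CH2), and (S)-glyceraldehyde acetonide and (R)-2-methylbutanoic acid are bought as single enantiomers.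

## Route

Step 1
Reactants: 1 nerol
Product: 2 neryl tert-butyldimethylsilyl ether
Conditions: TBSCl, imidazole, CH2Cl2, 0 °C → rt
Reagents that add atoms: tert-butyldimethylsilyl chloride, CC(C)(C)[Si](C)(C)Cl
Why: Imidazole-promoted silylation (silyl ether protection) of the only hydroxyl group; no stereocentre is formed and the Z alkene is untouched.

Step 2
Reactants: 2 neryl tert-butyldimethylsilyl ether
Product: 3 (4Z)-6-(tert-butyldimethylsilyloxy)-4-methylhex-4-enal
Conditions: O3 (1 equiv), CH2Cl2, −78 °C; then Me2S, −78 °C → rt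
Reagents that add atoms: ozone, [O-][O+]=O
Why: Chemoselective ozonolysis with reductive work-up: the isopropylidene alkene is more electron-rich than the alkene bearing the inductively withdrawing allylic silyloxy group, so one equivalent of ozone cuts only the former and the Z C4=C5 geometry is kept.

Step 3
Reactants: 3 (4Z)-6-(tert-butyldimethylsilyloxy)-4-methylhex-4-enal; 4 ethyl (triphenylphosphoranylidene)acetate
Product: 6 ethyl (2Z,6Z)-8-(tert-butyldimethylsilyloxy)-2-iodo-6-methylocta-2,6-dienoate, via iodo ylide 5 (not isolated)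
Conditions: 4, N-iodosuccinimide, CH2Cl2, −20 °C; then 3, −20 °C → rt
Reagents that add atoms: ethyl (triphenylphosphoranylidene)acetate (4), CCOC(=O)C=P(c1ccccc1)(c1ccccc1)c1ccccc1; N-iodosuccinimide, O=C1CCC(=O)N1I
Why: Wittig olefination with a stabilised α-iodo ylide made in situ by electrophilic iodination of 4; as with other stabilised ylides the ester ends up trans to the chain, which gives the (2Z)-iodoenoate and places iodine exactly where C9 must sit (cis to C2).

Step 4
Reactants: 6 ethyl (2Z,6Z)-8-(tert-butyldimethylsilyloxy)-2-iodo-6-methylocta-2,6-dienoate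
Product: 7 (2Z,6Z)-8-(tert-butyldimethylsilyloxy)-2-iodo-6-methylocta-2,6-dien-1-ol
Conditions: i-Bu2AlH (2.2 equiv), CH2Cl2, −78 °C; aqueous potassium sodium tartrate
Reagents that add atoms: none
Why: 1,2-Reduction of the enoate with i-Bu2AlH at low temperature; the alkenyl iodide, the silyl ether and both alkene geometries are inert.

Step 5
Reactants: 7 (2Z,6Z)-8-(tert-butyldimethylsilyloxy)-2-iodo-6-methylocta-2,6-dien-1-ol; 8 (4S)-2,2-dimethyl-1,3-dioxolane-4-carbaldehyde
Product: 9 (1R,2Z,6Z)-8-(tert-butyldimethylsilyloxy)-1-[(4S)-2,2-dimethyl-1,3-dioxolan-4-yl]-2-(hydroxymethyl)-6-methylocta-2,6-dien-1-ol (9R)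
Conditions: CrCl2 (4 equiv), NiCl2 (2 mol %), DMF, rt
Reagents that add atoms: (4S)-2,2-dimethyl-1,3-dioxolane-4-carbaldehyde (8), O=C[C@@H]1COC(C)(C)O1
Why: Nozaki–Hiyama–Kishi coupling: NiCl2-catalysed conversion of the alkenyl iodide into the alkenylchromium retains the alkene geometry and tolerates the free hydroxyl (as an alkoxide it is too poor a leaving group for allene formation), and polar Felkin–Anh attack on the α-alkoxy aldehyde gives mainly the anti (erythro) adduct, which sets C9 as R, the minor epimer being removed by chromatography.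

Step 6
Reactants: 9 the 9R diol; 10 (2R)-2-methylbutanoic acid
Product: 12 14-O-[(2R)-2-methylbutanoyl]-9-O-acetyl derivative of 9, via monoester 11 (not isolated)
Conditions: 10 (1.05 equiv), N,N'-diisopropylcarbodiimide, 4-(dimethylamino)pyridine (10 mol %), CH2Cl2, 0 °C; then Ac2O, rt
Reagents that add atoms: (2R)-2-methylbutanoic acid (10), CC[C@@H](C)C(=O)O; acetic anhydride, CC(=O)OC(C)=O
Why: Steglich esterification takes the primary allylic hydroxyl in preference to the hindered secondary one, and 4-(dimethylamino)pyridine-catalysed acetylation in the same flask caps O9 before any 1,3-acyl shift; no chain stereocentre is touched, and the catalytic base at 0 °C does not epimerise the α-centre of 10.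

Step 7
Reactants: 12 the acetonide diester
Product: 13 [(2Z,6Z)-2-[(1R)-1-acetoxy-2-oxoethyl]-8-hydroxy-6-methylocta-2,6-dien-1-yl] (2R)-2-methylbutanoate (C8 aldehyde and free C6 alcohol)
Conditions: H5IO6 (3 equiv), THF–H2O 4:1, 0 °C → rt
Reagents that add atoms: none
Why: Periodic acid first acts as an acid (hydrolysis of the terminal acetonide and of the primary silyl ether) and then as the oxidant of a Malaprade glycol cleavage, so the former dioxolane CH becomes the C8 aldehyde, its CH2 leaves as formaldehyde, and C9 stays intact because the medium is never basic.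

Step 8
Reactants: 13 the α-acetoxy aldehyde; 14 methyl 2-(bromomethyl)acrylate
Product: 17 methyl 2-[(2R,3S)-3-substituted oxiran-2-yl]acrylate bearing the 9R-acetoxy chain and the free C6 alcohol (7R,8S,9R trans epoxide), via sulfonium bromide 15 (not isolated), via sulfonium ylide 16 (not isolated)
Conditions: 14, tetrahydrothiophene, THF, rt; LiN(SiMe3)2 (0.95 equiv to salt), −78 °C; then 13, −78 → −30 °C
Reagents that add atoms: methyl 2-(bromomethyl)acrylate (14), C=C(CBr)C(=O)OC
Why: Corey–Chaykovsky-type epoxidation with an allylic sulfonium ylide: the ylide is far less basic than an alkoxide, so the free hydroxyl and the acidic C9–H survive, polar Felkin–Anh attack anti to the acetoxy group sets C8 as S (erythro to C9), and the C7 configuration (mainly trans epoxide) does not matter because C7 becomes planar again in step 10.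

Step 9
Reactants: 17 the vinyl epoxide alcohol
Product: 18 the corresponding (Z)-enal (C6 aldehyde; 7R,8S,9R)
Conditions: TEMPO (2,2,6,6-tetramethylpiperidin-1-oxyl, 10 mol %), PhI(OAc)2, CH2Cl2, 0 °C → rt
Reagents that add atoms: none
Why: Oxoammonium (TEMPO/PhI(OAc)2) oxidation of the only hydroxyl group, a method that turns neryl-type Z allylic alcohols into Z enals without isomerisation and leaves the epoxide, acrylate and esters alone.

Step 10
Reactants: 18 the epoxy-enal
Product: 22 target CNP0005248.2, via allylic iodide 19 (not isolated), via allylchromium chelate 20 (not isolated), via dihydroxy ester 21 (not isolated)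
Conditions: CrCl2 (8 equiv), LiI (4 equiv), THF, 0.002 M, slow addition of 18, rt; then pH 4 citrate buffer, rt
Reagents that add atoms: none
Why: Proposed new method: iodide opens the 2-(oxiranyl)acrylate in SN2′ fashion (conjugate addition with epoxide opening) to the (Z)-allylic iodide 19, and two CrCl2 reduce it to an allylchromium held by the O8 alkoxide in the six-membered chelate 20; this adds through C7 to the chromium-bound C6 enal in a bicyclo[2.2.2]-like transition state that keeps the enal substituent C5 next to the allyl bridge and still lets the five-atom tether reach C9 (ring torsions anti about C6–C7, gauche about C7–C8), which gives 6R,7S (1,3-anti diol, C5/C8 trans) from 8S; the inert trivalent chromium alkoxides hold the acetate in place until the mildly acidic quench, where O6 closes the trans-fused γ-lactone (a cis-fused 8,12-lactone would force a nearly eclipsed torsion into the ten-membered ring, and 8β-hydroxy-6,12-germacranolides do not relactonise); the closest known reactions are the CrCl2/LiI addition of 1,3-diene monoepoxides to aldehydes, which gives 2-vinyl-1,3-diols of the same relative configuration (Takai–Utimoto type), and intramolecular Nozaki–Hiyama allylation–lactonisation of germacranolide precursors, and what is new is their union in a ten-membered ring closure on an unprotected, fully acylated substrate.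

## Compound list
1 | nerol, (2Z)-3,7-dimethylocta-2,6-dien-1-ol | OC/C=C(/C)CCC=C(C)C | starting material
2 | neryl tert-butyldimethylsilyl ether | CC(C)(C)[Si](C)(C)OC/C=C(/C)CCC=C(C)C | intermediate
3 | (4Z)-6-(tert-butyldimethylsilyloxy)-4-methylhex-4-enal | CC(C)(C)[Si](C)(C)OC/C=C(/C)CCC=O | intermediate
4 | ethyl (triphenylphosphoranylidene)acetate | CCOC(=O)C=P(c1ccccc1)(c1ccccc1)c1ccccc1 | starting material
5 | ethyl iodo(triphenylphosphoranylidene)acetate (iodo ylide) | CCOC(=O)C(I)=P(c1ccccc1)(c1ccccc1)c1ccccc1 | intermediate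
6 | ethyl (2Z,6Z)-8-(tert-butyldimethylsilyloxy)-2-iodo-6-methylocta-2,6-dienoate | CC(C)(C)[Si](C)(C)OC/C=C(/C)CC/C=C(/C(=O)OCC)I | intermediate
7 | (2Z,6Z)-8-(tert-butyldimethylsilyloxy)-2-iodo-6-methylocta-2,6-dien-1-ol | CC(C)(C)[Si](C)(C)OC/C=C(/C)CC/C=C(/CO)I | intermediate
8 | (4S)-2,2-dimethyl-1,3-dioxolane-4-carbaldehyde, (S)-glyceraldehyde acetonide | O=C[C@@H]1COC(C)(C)O1 | starting material
9 | anti coupling product, 9R carbinol next to the (4S)-dioxolane, free C14 alcohol | CC(C)(C)[Si](C)(C)OC/C=C(/C)CC/C=C(/CO)[C@@H](O)[C@@H]1COC(C)(C)O1 | intermediate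
10 | (2R)-2-methylbutanoic acid | CC[C@@H](C)C(=O)O | starting material
11 | 14-O-[(2R)-2-methylbutanoyl] monoester of 9 | CC(C)(C)[Si](C)(C)OC/C=C(/C)CC/C=C(/COC(=O)[C@H](C)CC)[C@@H](O)[C@@H]1COC(C)(C)O1 | intermediate
12 | 9-O-acetyl-14-O-[(2R)-2-methylbutanoyl] derivative of 9 | CC(C)(C)[Si](C)(C)OC/C=C(/C)CC/C=C(/COC(=O)[C@H](C)CC)[C@@H](OC(C)=O)[C@@H]1COC(C)(C)O1 | intermediate
13 | (9R)-α-acetoxy C8 aldehyde with free C6 alcohol | OC/C=C(/C)CC/C=C(/COC(=O)[C@H](C)CC)[C@@H](OC(C)=O)C=O | intermediate
14 | methyl 2-(bromomethyl)acrylate | C=C(CBr)C(=O)OC | starting material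
15 | 1-[2-(methoxycarbonyl)prop-2-enyl]tetrahydrothiophenium bromide | C=C(C[S+]1CCCC1)C(=O)OC.[Br-] | intermediate
16 | the derived sulfonium ylide | C=C([CH-][S+]1CCCC1)C(=O)OC | intermediate
17 | (7R,8S,9R)-2-(oxiranyl)acrylate with free C6 alcohol (trans epoxide drawn; the C7 epimer converges) | OC/C=C(/C)CC/C=C(/COC(=O)[C@H](C)CC)[C@@H](OC(C)=O)[C@H]1O[C@@H]1C(=C)C(=O)OC | intermediate
18 | (7R,8S,9R)-epoxy-enal | O=C/C=C(/C)CC/C=C(/COC(=O)[C@H](C)CC)[C@@H](OC(C)=O)[C@H]1O[C@@H]1C(=C)C(=O)OC | intermediate
19 | (Z)-2-(iodomethyl)-4-hydroxy enoate (8S,9R; alkoxide in the flask, drawn as the alcohol) | O=C/C=C(/C)CC/C=C(/COC(=O)[C@H](C)CC)[C@@H](OC(C)=O)[C@@H](O)/C=C(/C(=O)OC)CI | intermediate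
20 | six-membered O8–Cr–C13 allylchromium chelate | O=C/C=C(/C)CC/C=C(/COC(=O)[C@H](C)CC)[C@@H](OC(C)=O)[C@H]1O[Cr](Cl)CC(C(=O)OC)=C1 | intermediate
21 | ten-membered 6,8-dihydroxy methyl ester (spatial arrangement of the target at C6–C9) | COC(=O)C(=C)[C@H]1[C@H](O)/C=C(/C)CC/C=C(/COC(=O)[C@H](C)CC)[C@@H](OC(C)=O)[C@H]1O | intermediate
22 | [(3aR,4S,5R,6Z,10Z,11aR)-5-acetoxy-4-hydroxy-10-methyl-3-methylidene-2-oxo-2,3,3a,4,5,8,9,11a-octahydrocyclodeca[b]furan-6-yl]methyl (2R)-2-methylbutanoate | C=C1C(=O)O[C@@H]2/C=C(/C)CC/C=C(/COC(=O)[C@H](C)CC)[C@@H](OC(C)=O)[C@@H](O)[C@@H]12 | target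

## Step count and risks
Total step count: 10. Longest linear sequence: 10 (nerol to target).

**Step 10.** The possible failures are oligomerisation, Z to E drift of the enal under LiI and trivalent chromium, an acetyl shift from O9 to the O8 alkoxide, and closure of the 8,12-lactone. The fallback gives up the chelate and the free alkoxide and works with O8 blocked. It sets out from 18 and comes back at 22. MgBr2·OEt2 in Et2O opens the oxiranyl acrylate in SN2′ fashion to the (Z)-allylic bromide with free 8-OH F1. Et3SiOTf and 2,6-lutidine convert it into the 8-O-triethylsilyl ether F2. A conventional high-dilution CrCl2 ring closure of this protected allylic bromide goes through an open, non-chelated allylchromium. Only O6 can then lactonise on acidic work-up, and no alkoxide sits next to the acetate; this gives the 8-O-triethylsilyl lactone F3. HF·pyridine then releases 22.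

**Step 8.** The possible failures are weak Felkin control at C8, an acetyl shift in the betaine, and self-condensation of the acrylate ylide. The fallback does not rebuild C8 but keeps the purchased stereocentre as C8 and turns the dioxolane CH2 into C7. It sets out from 12 and comes back at 18. Aqueous AcOH removes the acetonide and the silyl ether to give the triol F4. TEMPO/PhI(OAc)2 (2.2 equiv) oxidises both primary alcohols to the enal α-hydroxy aldehyde F5. [1-(Methoxycarbonyl)ethenyl]diisobutylaluminium, made from methyl propiolate and i-Bu2AlH, adds to the saturated aldehyde to give the Baylis–Hillman-type 7,8-diol F6 as C7 epimers. Mitsunobu cyclodehydration (PPh3, diisopropyl azodicarboxylate) activates the allylic C7 hydroxyl, and O8 displaces it. This gives 18 with the C8–O bond untouched, and the C7 epimers again converge.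

**Step 5.** The possible failures are a modest anti/syn ratio at C9 and sluggish coupling of the hindered alkenyl iodide. The fallback sets C9 by hydride delivery instead of by the C–C bond formation. It sets out from 9 (taken on as the C9 epimer mixture) and comes back at 11. Selective esterification gives 11 as an epimer mixture, which is isolated this time. Dess–Martin periodinane converges both epimers to the enone F7. Chelation-controlled 1,2-reduction with Zn(BH4)2 (Cram chelate between the ketone and the dioxolane α-oxygen) returns the anti alcohol 11, which is then acetylated to 12.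

## Further compounds
F1 | step 10 | (Z)-allylic bromide with free 8-OH (8S,9R) | O=C/C=C(/C)CC/C=C(/COC(=O)[C@H](C)CC)[C@@H](OC(C)=O)[C@@H](O)/C=C(/C(=O)OC)CBr
F2 | step 10 | 8-O-triethylsilyl ether of F1 | O=C/C=C(/C)CC/C=C(/COC(=O)[C@H](C)CC)[C@@H](OC(C)=O)[C@@H](O[Si](CC)(CC)CC)/C=C(/C(=O)OC)CBr
F3 | step 10 | 8-O-triethylsilyl lactone (silyl ether of 22) | C=C1C(=O)O[C@@H]2/C=C(/C)CC/C=C(/COC(=O)[C@H](C)CC)[C@@H](OC(C)=O)[C@@H](O[Si](CC)(CC)CC)[C@@H]12
F4 | step 8 | triol (C6, C7 and C8 hydroxyls free; 8S,9R) | OC/C=C(/C)CC/C=C(/COC(=O)[C@H](C)CC)[C@@H](OC(C)=O)[C@@H](O)CO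
F5 | step 8 | enal α-hydroxy aldehyde (C6 and C7 aldehydes; 8R,9R) | O=C/C=C(/C)CC/C=C(/COC(=O)[C@H](C)CC)[C@@H](OC(C)=O)[C@@H](O)C=O
F6 | step 8 | Baylis–Hillman-type 7,8-diol (C7 epimers; 8S,9R) | O=C/C=C(/C)CC/C=C(/COC(=O)[C@H](C)CC)[C@@H](OC(C)=O)[C@@H](O)C(O)C(=C)C(=O)OC
F7 | step 5 | C9 enone of monoester 11 | CC(C)(C)[Si](C)(C)OC/C=C(/C)CC/C=C(/COC(=O)[C@H](C)CC)C(=O)[C@@H]1COC(C)(C)O1
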